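**Strategy.** The γ-lactone is closed last, at carbon: C14 is joined to C13, the spiro carbon shared by the tetrahydrofuran (O–C9–C11–C12–C13) and the lactone (C13–C14–C15–O–C16). The precursor is a tetrahydrofuran-2-carboxylic ester whose alcohol part ends in a diazomethyl group (C14). A cobalt(II) metalloradical turns C14 into a carbene radical that abstracts the C13–H hydrogen, which is weakened by the ring oxygen and the C16 carbonyl and lies 1,5 to C14, and then bonds to C13. One operation makes the quaternary stereocentre, the second spiro ring and a bare CH2 at C14. The cis-decalin comes from a quinone Diels–Alder reaction, the tetrahydrofuran from a radical–polar [3+2] annulation.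

Key step: step 11

**Remarks.**
- Numbering: labdane locants are used. Decalin C1–C10 (C4 gem-dimethyl, C5 and C10 ring fusion, C6 oxygenated, C8 bearing CH3-17, C9 spiro, CH3-20 on C10); side chain C11–C16 (C13 second spiro carbon, C16 lactone carbonyl).
- Configuration: the SMILES is read as 5S,6S,8R,9R,10R,13R, a cis-fused decalin with H-5, CH3-20, O-6, CH3-17 and O-9 on one face.
- Assumption: the two faces at C13 are nearly equivalent to reagents (C8 and C10 each turn an equatorial methyl toward the tetrahydrofuran), so C13 is set by catalyst control. In steps 1, 7 and 11 the catalyst enantiomer called for is the one expected to give the sense shown; the antipode is equally accessible.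

**Route**

Step 1
Reactants: 1 2,6-dimethyl-1,4-benzoquinone; 2 4-methylpenta-1,3-diene
Product: 3 (4aS,8aR)-2,5,5,8a-tetramethyl-4a,5,8,8a-tetrahydronaphthalene-1,4-dione
Conditions: (S)-B-(o-tolyl)oxazaborolidinium triflimide (from (S)-α,α-diphenylprolinol, 20 mol %), 2 (5 equiv), CH2Cl2, −78 → −40 °C
Reagents that add atoms: none
Why: Catalytic enantioselective Diels–Alder reaction in which the cationic oxazaborolidine binds the unhindered quinone C4=O (C6 of the target), so the CH2 terminus of the diene bonds to the methyl-bearing β-carbon (C10) and the CMe2 terminus to the CH carbon (C5); suprafacial addition fixes H-5 and CH3-20 cis, and the catalyst directs the diene to the 2Re,3Si face of the quinone (5S,10R).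

Step 2
Reactants: 3
Product: 4 (4aS,8aR)-2,5,5,8a-tetramethyloctahydronaphthalene-1,4-dione (C2 epimers, i.e. epimers at C8)
Conditions: H2 (3 atm), 10 % Pd/C, EtOAc, rt
Reagents that add atoms: none
Why: Heterogeneous catalytic hydrogenation saturates the ring-A alkene and the ene-dione C7=C8 bond (C10 is quaternary, so no aromatisation); C8 forms as an inconsequential epimer mixture that is equilibrated in step 4.

Step 3
Reactants: 4
Product: 5 (4S,4aS,8aR)-4-hydroxy-2,5,5,8a-tetramethyloctahydronaphthalen-1(2H)-one (C2 epimers)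
Conditions: Prelog-selective ketoreductase, NADP+ (cat.), iPrOH (10 % v/v), phosphate buffer pH 7.0, DMSO (5 %), 30 °C
Reagents that add atoms: none
Why: Enzymatic ketone reduction (ketoreductase, NADPH recycled by isopropanol) that accepts only the unhindered C6 carbonyl (C9 is flanked by quaternary C10 and by C8) and delivers hydride to its Re face (large = C5 side, small = C7), giving the 6S alcohol; pH 7 avoids enolisation toward C5.

Step 4
Reactants: 5
Product: 7 (1S,3R,4aR,8aS)-3,4a,8,8-tetramethyl-4-methylidenedecahydronaphthalen-1-ol, via 8R-hydroxy ketone 6 (not isolated)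
Conditions: Ph3PCH3Br (3.5 equiv), KOtBu (3.6 equiv), toluene, 100 °C
Reagents that add atoms: methyltriphenylphosphonium bromide, C[P+](c1ccccc1)(c1ccccc1)c1ccccc1.[Br-]
Why: Wittig methylenation of a hindered ketone under forcing conditions; excess KOtBu first equilibrates C8, the only enolisable position of the C9 ketone, to the equatorial 8R epimer (the 8S epimer would place CH3-17 syn-axial to C1), and the ylide then converts C9=O into the exocyclic methylene while the C6 alkoxide stays inert.

Step 5
Reactants: 7; 8 ethyl bromopyruvate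
Product: 9 ethyl (5S,6S,8R,9R,10R)-9,13-epoxy-6-hydroxy-14,15-dinorlabd-12-en-16-oate (spiro-4,5-dihydrofuran-2-carboxylate at C9)
Conditions: 8 (1.5 equiv), fac-Ir(ppy)3 (1 mol %), 2,6-lutidine (2 equiv), MeCN, blue LEDs, rt
Reagents that add atoms: none
Why: Photoredox atom-transfer radical addition with radical–polar crossover (formal [3+2], interrupted Feist–Bénary-type dihydrofuran synthesis): the 2-oxoalkyl radical adds to the CH2 terminus (C11), the tertiary C9 radical is oxidised to the cation, the ketone oxygen closes the five-membered ring and loss of H-12 gives the enol ether; oxygen attacks C9 axially, opposite the axial C1–C10 bond, so O-9 is cis to CH3-17 and CH3-20 (9R), which is also the more stable O-axial/C11-equatorial spiro ether.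

Step 6
Reactants: 9
Product: 10 (5S,6S,8R,9R,10R)-9,13-epoxy-6-hydroxy-14,15-dinorlabd-12-en-16-oic acid
Conditions: LiOH·H2O (3 equiv), THF/H2O 3:1, rt; then 1 M HCl to pH 3
Reagents that add atoms: lithium hydroxide, [Li+].[OH-]
Why: Ester saponification (BAc2); the enol ether and the tertiary spiro ether are stable to hydroxide.

Step 7
Reactants: 10
Product: 11 (5S,6S,8R,9R,10R,13S)-9,13-epoxy-6-hydroxy-14,15-dinorlabdan-16-oic acid
Conditions: [Ir(cod)((Sa,S)-SpiroPHOX)]BArF (1 mol %), H2 (6 atm), Et3N (0.5 equiv), MeOH, rt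
Reagents that add atoms: none
Why: Carboxylate-directed iridium-catalysed asymmetric hydrogenation of an α-alkoxy-α,β-unsaturated acid with a chiral spiro phosphine–oxazoline ligand; the 13S C–H stereocentre is set by the catalyst, since the substrate offers almost no facial bias.

Step 8
Reactants: 11; 12 allyl bromide
Product: 13 allyl (5S,6S,8R,9R,10R,13S)-9,13-epoxy-6-hydroxy-14,15-dinorlabdan-16-oate
Conditions: 12 (1.2 equiv), K2CO3 (1.5 equiv), DMF, rt
Reagents that add atoms: none
Why: SN2 O-alkylation of the carboxylate; carbonate does not alkylate the hindered C6 hydroxyl and does not enolise the C13–H centre.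

Step 9
Reactants: 13
Product: 14 allyl (5S,6S,8R,9R,10R,13S)-6-acetoxy-9,13-epoxy-14,15-dinorlabdan-16-oate
Conditions: Ac2O (3 equiv), DMAP (0.1 equiv), pyridine, rt
Reagents that add atoms: acetic anhydride, CC(=O)OC(C)=O
Why: DMAP-catalysed acylation of the equatorial C6 alcohol installs the acetate before any oxidant is used.

Step 10
Reactants: 14
Product: 16 2-[(tert-butyldimethylsilyl)hydrazinylidene]ethyl (5S,6S,8R,9R,10R,13S)-6-acetoxy-9,13-epoxy-14,15-dinorlabdan-16-oate, via 2-oxoethyl ester 15 (not isolated)
Conditions: O3, CH2Cl2, −78 °C, then PPh3; concentrate; TBSNHNHTBS (1.05 equiv), Sc(OTf)3 (0.01 mol %), CH2Cl2, 0 °C → rt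
Reagents that add atoms: 1,2-bis(tert-butyldimethylsilyl)hydrazine, CC(C)(C)[Si](C)(C)NN[Si](C)(C)C(C)(C)C
Why: Ozonolysis of the only alkene (allyl ester to 2-oxoethyl ester, reductive work-up) followed by Lewis-acid-catalysed condensation with the bis-silyl hydrazine gives the N-silyl hydrazone under neutral conditions, which avoids the base-induced loss of the β-acyloxy group that a sulfonylhydrazone anion would suffer.

Step 11
Reactants: 16
Product: 18 (5S,6S,8R,9R,10R,13R)-6-acetoxy-9,13-epoxylabdan-16,15-olide (target), via 2-diazoethyl ester 17 (not isolated)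
Conditions: PhIF2 (1.05 equiv), 2-chloropyridine (2 equiv), CH2Cl2, −78 °C; then [Co(Por*)] (D2-symmetric chiral amidoporphyrin Co(II) complex, 5 mol %), −78 → 0 °C
Reagents that add atoms: none
Why: Oxidation of the N-silyl hydrazone gives the 2-diazoethyl ester 17, which the Co(II) metalloradical converts, with loss of N2, into an α-Co(III)-alkyl radical at C14; this abstracts the C13–H hydrogen through a six-membered transition state (1,5-HAT across C15–O–C16), and the C13 radical then displaces cobalt from C14, closing the γ-lactone C13–C14–C15–O–C16 by 5-exo-tet radical substitution and leaving C14 as CH2. The closest known reaction type is the Co(II)–porphyrin metalloradical 1,5-C–H alkylation with aliphatic diazo compounds derived from aldehyde hydrazones, which builds five-membered rings at C–H bonds α to oxygen or nitrogen. C13 is the only new stereocentre: C14 should take the place of H on the face from which it was abstracted, because rebound inside the porphyrin pocket is expected to be faster than rotation about the C13–C16 bond of the captodative radical, so 13S (C–H) becomes 13R; the amidoporphyrin, used as the matched enantiomer, favours the same face if the radical relaxes. The step needs hydrogen abstraction at C13–H in preference to 1,2-H shift to the vinyl ester, azine formation and abstraction elsewhere; this rests on the metalloradical (not free-carbene) pathway, on the low C13–H bond strength (α to ring O and to the C16 carbonyl) and on the absence of any other C–H 1,5 to C14.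

**Compound list**

1 | 2,6-dimethyl-1,4-benzoquinone | CC1=CC(=O)C=C(C)C1=O | starting material
2 | 4-methylpenta-1,3-diene | C=CC=C(C)C | starting material
3 | (4aS,8aR)-2,5,5,8a-tetramethyl-4a,5,8,8a-tetrahydronaphthalene-1,4-dione (cis-fused adduct) | O=C1C=C(C)C(=O)[C@]2(C)CC=CC(C)(C)[C@H]12 | intermediate
4 | (4aS,8aR)-2,5,5,8a-tetramethyloctahydronaphthalene-1,4-dione, C2 (labdane C8) epimers | O=C1CC(C)C(=O)[C@]2(C)CCCC(C)(C)[C@H]12 | intermediate
5 | (4S,4aS,8aR)-4-hydroxy-2,5,5,8a-tetramethyloctahydronaphthalen-1(2H)-one, C2 epimers | O[C@H]1CC(C)C(=O)[C@]2(C)CCCC(C)(C)[C@H]12 | intermediate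
6 | (2R,4S,4aS,8aR)-4-hydroxy-2,5,5,8a-tetramethyloctahydronaphthalen-1(2H)-one (8R epimer, formed in the flask as its alkoxide) | O[C@H]1C[C@@H](C)C(=O)[C@]2(C)CCCC(C)(C)[C@H]12 | intermediate
7 | (1S,3R,4aR,8aS)-3,4a,8,8-tetramethyl-4-methylidenedecahydronaphthalen-1-ol | O[C@H]1C[C@@H](C)C(=C)[C@]2(C)CCCC(C)(C)[C@H]12 | intermediate
8 | ethyl bromopyruvate | CCOC(=O)C(=O)CBr | starting material
9 | ethyl (5S,6S,8R,9R,10R)-9,13-epoxy-6-hydroxy-14,15-dinorlabd-12-en-16-oate | O[C@H]1C[C@@H](C)[C@]2(CC=C(C(=O)OCC)O2)[C@]2(C)CCCC(C)(C)[C@H]12 | intermediate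
10 | (5S,6S,8R,9R,10R)-9,13-epoxy-6-hydroxy-14,15-dinorlabd-12-en-16-oic acid | O[C@H]1C[C@@H](C)[C@]2(CC=C(C(=O)O)O2)[C@]2(C)CCCC(C)(C)[C@H]12 | intermediate
11 | (5S,6S,8R,9R,10R,13S)-9,13-epoxy-6-hydroxy-14,15-dinorlabdan-16-oic acid | O[C@H]1C[C@@H](C)[C@]2(CC[C@@H](C(=O)O)O2)[C@]2(C)CCCC(C)(C)[C@H]12 | intermediate
12 | allyl bromide | C=CCBr | starting material
13 | allyl ester of 11 | O[C@H]1C[C@@H](C)[C@]2(CC[C@@H](C(=O)OCC=C)O2)[C@]2(C)CCCC(C)(C)[C@H]12 | intermediate
14 | 6-O-acetate of 13 | CC(=O)O[C@H]1C[C@@H](C)[C@]2(CC[C@@H](C(=O)OCC=C)O2)[C@]2(C)CCCC(C)(C)[C@H]12 | intermediate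
15 | 2-oxoethyl ester (aldehyde from 14) | CC(=O)O[C@H]1C[C@@H](C)[C@]2(CC[C@@H](C(=O)OCC=O)O2)[C@]2(C)CCCC(C)(C)[C@H]12 | intermediate
16 | N-(tert-butyldimethylsilyl)hydrazone of 15 | CC(=O)O[C@H]1C[C@@H](C)[C@]2(CC[C@@H](C(=O)OCC=NN[Si](C)(C)C(C)(C)C)O2)[C@]2(C)CCCC(C)(C)[C@H]12 | intermediate
17 | 2-diazoethyl ester | CC(=O)O[C@H]1C[C@@H](C)[C@]2(CC[C@@H](C(=O)OCC=[N+]=[N-])O2)[C@]2(C)CCCC(C)(C)[C@H]12 | intermediate
18 | (5S,6S,8R,9R,10R,13R)-6-acetoxy-9,13-epoxylabdan-16,15-olide | CC(=O)O[C@H]1C[C@@H](C)[C@]2(CC[C@]3(CCOC3=O)O2)[C@]2(C)CCCC(C)(C)[C@H]12 | target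

**Totals.** Total step count: 11. Longest linear sequence: 11 steps (1 and 2 to 18).

**Steps most likely to fail**

Step 11. The Co-bound C14 radical may not reach the C13–H bond because the ester linkage stays s-trans, so that 1,2-hydrogen shift to the vinyl ester or azine formation takes over; or the C13 radical relaxes and facial selectivity is lost. The fallback sets out from 13 and returns at 18. The dianion of 13 (LDA, 2.2 equiv, THF/DMPU, −78 °C) should be C-alkylated at C13 with tert-butyl(2-iodoethoxy)dimethylsilane (−78 → −30 °C, below the onset of ester-enolate Claisen rearrangement) to give the C13-quaternary allyl ester F1 as a pair of C13 epimers, of which the one shown is separated by chromatography. Acid methanolysis (TsOH, MeOH, rt) should remove the silyl group, and the freed primary alcohol lactonises onto the allyl ester to give the hydroxy spirolactone F2. Acetylation (Ac2O, DMAP, pyridine) then gives 18.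

Step 5. The C9 cation may suffer 1,2-shift of CH3-20 or proton loss before the ketone oxygen captures it, or the weakly nucleophilic keto-ester oxygen may fail to close the ring. The fallback sets out from 7 and returns at 10. Epoxidation (mCPBA, NaHCO3, CH2Cl2, 0 °C; axial attack opposite C1) should give the spiro-oxirane F3 with oxygen on the required face. Opening at the CH2 terminus with lithium acetylide–ethylenediamine (DMSO, rt) gives the homopropargylic tertiary alcohol F4. Endo-cycloisomerisation through a molybdenum vinylidene (Mo(CO)6, Et3N, Et2O, hν) gives the spiro-2,3-dihydrofuran F5. Lithiation at C13 (t-BuLi, 3 equiv, THF, −78 → 0 °C) and carboxylation (CO2, then HCl) give 10.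

Step 1. The strongly acidic catalyst may oligomerise the diene, or cycloaddition at the hindered CMe2 terminus may be too slow at low temperature. The fallback sets out from 1 and 2 and returns at 5. Uncatalysed cycloaddition at 12 kbar (CH2Cl2, rt) should give 3 together with its enantiomer F6. Hydrogenation as in step 2 gives 4 together with F7. The ketoreductase of step 3 then acts on the racemate: it forms 5 from 4 and either leaves F7 untouched or reduces it to the diastereomeric 6S alcohol F8; in both cases 5 is separated by chromatography.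

**Further compounds**

F1 | step 11 | allyl (5S,6S,8R,9R,10R,13R)-13-[2-(tert-butyldimethylsilyloxy)ethyl]-9,13-epoxy-6-hydroxy-14,15-dinorlabdan-16-oate | O[C@H]1C[C@@H](C)[C@]2(CC[C@@](CCO[Si](C)(C)C(C)(C)C)(C(=O)OCC=C)O2)[C@]2(C)CCCC(C)(C)[C@H]12
F2 | step 11 | (5S,6S,8R,9R,10R,13R)-9,13-epoxy-6-hydroxylabdan-16,15-olide | O[C@H]1C[C@@H](C)[C@]2(CC[C@]3(CCOC3=O)O2)[C@]2(C)CCCC(C)(C)[C@H]12
F3 | step 5 | (5S,6S,8R,9R,10R)-9,11-epoxy spiro-oxirane of 7 | O[C@H]1C[C@@H](C)[C@]2(CO2)[C@]2(C)CCCC(C)(C)[C@H]12
F4 | step 5 | (1S,3R,4R,4aR,8aS)-3,4a,8,8-tetramethyl-4-(prop-2-yn-1-yl)decahydronaphthalene-1,4-diol | O[C@H]1C[C@@H](C)[C@](O)(CC#C)[C@]2(C)CCCC(C)(C)[C@H]12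
F5 | step 5 | (5S,6S,8R,9R,10R)-9,13-epoxy-14,15,16-trinorlabd-12-en-6-ol (spiro-2,3-dihydrofuran) | O[C@H]1C[C@@H](C)[C@]2(CC=CO2)[C@]2(C)CCCC(C)(C)[C@H]12
F6 | step 1 | (4aR,8aS)-2,5,5,8a-tetramethyl-4a,5,8,8a-tetrahydronaphthalene-1,4-dione (enantiomer of 3) | O=C1C=C(C)C(=O)[C@@]2(C)CC=CC(C)(C)[C@@H]12
F7 | step 1 | (4aR,8aS)-2,5,5,8a-tetramethyloctahydronaphthalene-1,4-dione, C2 epimers (enantiomer of 4) | O=C1CC(C)C(=O)[C@@]2(C)CCCC(C)(C)[C@@H]12
F8 | step 1 | (4S,4aR,8aS)-4-hydroxy-2,5,5,8a-tetramethyloctahydronaphthalen-1(2H)-one, C2 epimers | O[C@H]1CC(C)C(=O)[C@@]2(C)CCCC(C)(C)[C@@H]12
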